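The pyranone ring C is cut along C4–C4a and C2–C3, which excises a glycolyl C3–C4 unit and leaves O1–C8a=C4a of the phloroglucinol-type ring A joined to the para-oxygenated benzylic carbon C2. This C4a=C8a–O1–C2 array is a latent cationic 2-oxadiene: an O-aryl oxocarbenium ion, stabilised by ring B, whose C2 is electrophilic and whose C4a is nucleophilic. A catalytic, enantioselective oxa-Povarov-type [4+2] annulation with a glycolate-derived ketene acetal (nucleophilic C3, latent acylium C4) forges both bonds and both stereocentres of ring C in one operation. The precursor is an O-aryl O-pivaloyl acetal of 4-silyloxybenzaldehyde carrying the fully substituted, geranylated ring A.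

Key step: step 8

Assumption: step 8 is written for the squaramide enantiomer that delivers the 2R centre.

Step 1
Reactants: 1 5-methoxybenzene-1,3-diol
Product: 2 1-methoxy-3,5-bis(triisopropylsilyloxy)benzene
Conditions: TIPSCl (2.3 equiv), imidazole, DMF, rt → 40 °C
Reagents that add atoms: triisopropylsilyl chloride, CC(C)[Si](Cl)(C(C)C)C(C)C
Why: Imidazole-mediated silylation (silyl ether formation) of both phenols makes the two oxygen atoms meta to OMe bulky and equivalent; no stereocentre is formed.

Step 2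
Reactants: 2 1-methoxy-3,5-bis(triisopropylsilyloxy)benzene
Product: 3 2-bromo-1-methoxy-3,5-bis(triisopropylsilyloxy)benzene
Conditions: NBS (1.0 equiv), MeCN, −40 → 0 °C
Reagents that add atoms: N-bromosuccinimide, O=C1CCC(=O)N1Br
Why: Electrophilic aromatic bromination of the triply activated arene should occur at the position flanked by OMe and one OTIPS group, because the only alternative site lies between two TIPS ethers; no stereocentre is formed.

Step 3
Reactants: 3 2-bromo-1-methoxy-3,5-bis(triisopropylsilyloxy)benzene; 4 geranyl bromide [(2E)-1-bromo-3,7-dimethylocta-2,6-diene]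
Product: 6 2-[(2E)-3,7-dimethylocta-2,6-dien-1-yl]-1-methoxy-3,5-bis(triisopropylsilyloxy)benzene, via aryllithium 5 (not isolated)
Conditions: n-BuLi (1.05 equiv), THF, −78 °C; CuBr·SMe2 (10 mol %), then 4, −78 → 0 °C
Reagents that add atoms: none
Why: Bromine–lithium exchange followed by copper-catalysed allylic substitution of geranyl bromide (SN2 at the primary carbon, E-alkene retained) installs the C6 side chain, and the TIPS group is slow to undergo the retro-Brook shift at −78 °C; no stereocentre is formed.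

Step 4
Reactants: 6 2-[(2E)-3,7-dimethylocta-2,6-dien-1-yl]-1-methoxy-3,5-bis(triisopropylsilyloxy)benzene
Product: 7 4-[(2E)-3,7-dimethylocta-2,6-dien-1-yl]-3-methoxy-5-(triisopropylsilyloxy)phenol
Conditions: TBAF (1.0 equiv), THF, −78 → −30 °C; AcOH quench
Reagents that add atoms: none
Why: Fluoride-induced desilylation is expected to discriminate on steric grounds, cleaving the unhindered silyl ether para to the geranyl chain and sparing the one buttressed by it, which frees the future O1; no stereocentre is formed.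

Step 5
Reactants: 8 4-(tert-butyldimethylsilyloxy)benzaldehyde
Product: 9 chloro[4-(tert-butyldimethylsilyloxy)phenyl]methyl 2,2-dimethylpropanoate (racemic)
Conditions: PivCl (1.1 equiv), ZnCl2 (5 mol %), CH2Cl2, 0 °C → rt; used crude
Reagents that add atoms: pivaloyl chloride, CC(C)(C)C(Cl)=O
Why: ZnCl2-catalysed addition of an acyl chloride across the aldehyde C=O (α-chloroalkyl ester formation) gives a benzylic electrophile that carries a carboxylate as the future leaving group; the new stereocentre is racemic and is erased in step 8.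

Step 6
Reactants: 7 4-[(2E)-3,7-dimethylocta-2,6-dien-1-yl]-3-methoxy-5-(triisopropylsilyloxy)phenol; 9 chloro[4-(tert-butyldimethylsilyloxy)phenyl]methyl 2,2-dimethylpropanoate
Product: 11 [4-(tert-butyldimethylsilyloxy)phenyl]{4-[(2E)-3,7-dimethylocta-2,6-dien-1-yl]-3-methoxy-5-(triisopropylsilyloxy)phenoxy}methyl 2,2-dimethylpropanoate (racemic), via sodium phenoxide 10 (not isolated)
Conditions: NaH (1.05 equiv), THF/DMF, 0 °C; then 9, −20 → 0 °C; filtration through basic alumina
Reagents that add atoms: none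
Why: Williamson-type O-alkylation of the phenoxide by the α-chloroalkyl ester (the chemistry of acyloxymethyl aryl ethers) forms the O1–C2 bond, the hindered pivalate disfavouring acyl transfer and the polar medium favouring O- over C-alkylation; the acetal carbon is racemic and is planarised in step 8.

Step 7
Reactants: 12 2,2-dimethoxyacetaldehyde
Product: 13 tert-butyl[(2,2-dimethoxyethenyl)oxy]dimethylsilane
Conditions: TBSOTf (1.1 equiv), Et3N (1.5 equiv), Et2O, 0 °C → rt; 12 used as a dried CH2Cl2 extract of the commercial aqueous solution; distillation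
Reagents that add atoms: tert-butyldimethylsilyl triflate, CC(C)(C)[Si](C)(C)OS(=O)(=O)C(F)(F)F
Why: Soft enolisation with silyl triflate and amine (silyl enol ether formation) removes the only α-hydrogen, that of the acetal carbon, to give a ketene acetal with no geometrical isomers and no stereocentre.

Step 8
Reactants: 11 [4-(tert-butyldimethylsilyloxy)phenyl]{4-[(2E)-3,7-dimethylocta-2,6-dien-1-yl]-3-methoxy-5-(triisopropylsilyloxy)phenoxy}methyl 2,2-dimethylpropanoate; 13 tert-butyl[(2,2-dimethoxyethenyl)oxy]dimethylsilane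
Product: 16 (2R,3R)-3-(tert-butyldimethylsilyloxy)-2-[4-(tert-butyldimethylsilyloxy)phenyl]-6-[(2E)-3,7-dimethylocta-2,6-dien-1-yl]-5-methoxy-7-(triisopropylsilyloxy)chroman-4-one, via oxocarbenium triflate 14 (not isolated), via dimethyl ketal 15 (not isolated)
Conditions: 3-{[3,5-bis(trifluoromethyl)phenyl]amino}-4-({3,3-dimethyl-1-oxo-1-[2-(phenanthren-9-yl)pyrrolidin-1-yl]butan-2-yl}amino)cyclobut-3-ene-1,2-dione (10 mol %; the like diastereomer, its enantiomer chosen for (2R,3R)-16), TfOH (5 mol %), 13 (2.5 equiv), TBME, −78 → −40 °C; Et3N; then aq. citric acid (pH 3)/THF, 0 °C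
Reagents that add atoms: water, O
Why: Proposed new method: the squaramide-bound TfOH ionises acylal 11 with loss of pivalic acid (the carboxylate is the only competent leaving group) to the E-configured O-aryl oxocarbenium ion 14, whose C2 is attacked by the nucleophilic CH carbon of ketene acetal 13 (C2–C3 bond), while the developing dimethoxycarbenium centre at C4 is captured by C4a of ring A (C4–C4a bond) and rearomatisation returns the proton to the catalyst. The closest known reaction types are the oxa-Povarov cationic [4+2] annulation of O-aryl oxocarbenium ions with alkenes, the Povarov reaction under chiral urea/strong acid cocatalysis, and squaramide/silyl triflate-catalysed enantioselective additions of ketene acetals to acetal-derived aryl oxocarbenium ions; a ketene acetal as the 2π partner and an enantioselective oxygen variant are new. Ring C closes by a six-membered Friedel–Crafts attack of the arene on the exocyclic carbenium carbon (6-exo-trig at C4), the second bond of an asynchronous [4+2]. C2 is set by the chiral squaramide–triflate anion, which shields one face of the planar oxocarbenium ion so that C3 adds to the face leading to 2R; C3 is set relative to C2 by a compact synclinal transition state with the bulky OTBS group exo (anti to O1) and hydrogen inside, which gives the 2,3-trans diequatorial arrangement (3R). The step needs the ketene acetal to outcompete ring A and the geranyl alkenes for 14 (it is far more nucleophilic than either), closure at C4a and not C8 (the TIPS ether, pushed over C8 by the C6 geranyl chain, blocks that site, whereas C4a is flanked only by OMe), and survival of the geranyl chain (excess 13 buffers the medium, so no free strong acid is present at −78 °C). Mild aqueous acid then hydrolyses the strained, electron-rich benzylic dimethyl ketal 15 to ketone 16 without touching the silyl ethers.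

Step 9
Reactants: 16 (2R,3R)-3-(tert-butyldimethylsilyloxy)-2-[4-(tert-butyldimethylsilyloxy)phenyl]-6-[(2E)-3,7-dimethylocta-2,6-dien-1-yl]-5-methoxy-7-(triisopropylsilyloxy)chroman-4-one
Product: 17 (2R,3R)-6-[(2E)-3,7-dimethylocta-2,6-dien-1-yl]-3,7-dihydroxy-2-(4-hydroxyphenyl)-5-methoxychroman-4-one
Conditions: TBAF (4 equiv), AcOH (4 equiv), THF, 0 °C → rt
Reagents that add atoms: none
Why: Acetic acid-buffered fluoride cleaves the two aryl silyl ethers and the α-keto secondary silyl ether (global desilylation) without generating free phenoxides, so that ring C is not opened and C2 and C3 keep their configuration.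

Compound list
1 | 5-methoxybenzene-1,3-diol | COc1cc(O)cc(O)c1 | starting material
2 | 1-methoxy-3,5-bis(triisopropylsilyloxy)benzene | COc1cc(O[Si](C(C)C)(C(C)C)C(C)C)cc(O[Si](C(C)C)(C(C)C)C(C)C)c1 | intermediate
3 | 2-bromo-1-methoxy-3,5-bis(triisopropylsilyloxy)benzene | COc1cc(O[Si](C(C)C)(C(C)C)C(C)C)cc(O[Si](C(C)C)(C(C)C)C(C)C)c1Br | intermediate
4 | geranyl bromide, (2E)-1-bromo-3,7-dimethylocta-2,6-diene | BrC/C=C(\C)CCC=C(C)C | starting material
5 | [2-methoxy-4,6-bis(triisopropylsilyloxy)phenyl]lithium | COc1cc(O[Si](C(C)C)(C(C)C)C(C)C)cc(O[Si](C(C)C)(C(C)C)C(C)C)c1[Li] | intermediate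
6 | 2-[(2E)-3,7-dimethylocta-2,6-dien-1-yl]-1-methoxy-3,5-bis(triisopropylsilyloxy)benzene | COc1cc(O[Si](C(C)C)(C(C)C)C(C)C)cc(O[Si](C(C)C)(C(C)C)C(C)C)c1C/C=C(\C)CCC=C(C)C | intermediate
7 | 4-[(2E)-3,7-dimethylocta-2,6-dien-1-yl]-3-methoxy-5-(triisopropylsilyloxy)phenol | COc1cc(O)cc(O[Si](C(C)C)(C(C)C)C(C)C)c1C/C=C(\C)CCC=C(C)C | intermediate
8 | 4-(tert-butyldimethylsilyloxy)benzaldehyde | O=Cc1ccc(O[Si](C)(C)C(C)(C)C)cc1 | starting material
9 | chloro[4-(tert-butyldimethylsilyloxy)phenyl]methyl 2,2-dimethylpropanoate (racemic) | CC(C)(C)C(=O)OC(Cl)c1ccc(O[Si](C)(C)C(C)(C)C)cc1 | intermediate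
10 | sodium 4-[(2E)-3,7-dimethylocta-2,6-dien-1-yl]-3-methoxy-5-(triisopropylsilyloxy)phenoxide | COc1cc([O-])cc(O[Si](C(C)C)(C(C)C)C(C)C)c1C/C=C(\C)CCC=C(C)C.[Na+] | intermediate
11 | [4-(tert-butyldimethylsilyloxy)phenyl]{4-[(2E)-3,7-dimethylocta-2,6-dien-1-yl]-3-methoxy-5-(triisopropylsilyloxy)phenoxy}methyl 2,2-dimethylpropanoate (racemic) | CC(C)(C)C(=O)OC(Oc1cc(O[Si](C(C)C)(C(C)C)C(C)C)c(C/C=C(\C)CCC=C(C)C)c(OC)c1)c1ccc(O[Si](C)(C)C(C)(C)C)cc1 | intermediate
12 | 2,2-dimethoxyacetaldehyde | COC(OC)C=O | starting material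
13 | tert-butyl[(2,2-dimethoxyethenyl)oxy]dimethylsilane | COC(OC)=CO[Si](C)(C)C(C)(C)C | intermediate
14 | [4-(tert-butyldimethylsilyloxy)benzylidene]{4-[(2E)-3,7-dimethylocta-2,6-dien-1-yl]-3-methoxy-5-(triisopropylsilyloxy)phenyl}oxonium trifluoromethanesulfonate | COc1cc([O+]=Cc2ccc(O[Si](C)(C)C(C)(C)C)cc2)cc(O[Si](C(C)C)(C(C)C)C(C)C)c1C/C=C(\C)CCC=C(C)C.[O-]S(=O)(=O)C(F)(F)F | intermediate
15 | (2R,3R)-3-(tert-butyldimethylsilyloxy)-2-[4-(tert-butyldimethylsilyloxy)phenyl]-6-[(2E)-3,7-dimethylocta-2,6-dien-1-yl]-4,4,5-trimethoxy-7-(triisopropylsilyloxy)chromane | COc1c(C/C=C(\C)CCC=C(C)C)c(O[Si](C(C)C)(C(C)C)C(C)C)cc2c1C(OC)(OC)[C@H](O[Si](C)(C)C(C)(C)C)[C@@H](c1ccc(O[Si](C)(C)C(C)(C)C)cc1)O2 | intermediate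
16 | (2R,3R)-3-(tert-butyldimethylsilyloxy)-2-[4-(tert-butyldimethylsilyloxy)phenyl]-6-[(2E)-3,7-dimethylocta-2,6-dien-1-yl]-5-methoxy-7-(triisopropylsilyloxy)chroman-4-one | COc1c(C/C=C(\C)CCC=C(C)C)c(O[Si](C(C)C)(C(C)C)C(C)C)cc2c1C(=O)[C@H](O[Si](C)(C)C(C)(C)C)[C@@H](c1ccc(O[Si](C)(C)C(C)(C)C)cc1)O2 | intermediate
17 | (2R,3R)-6-[(2E)-3,7-dimethylocta-2,6-dien-1-yl]-3,7-dihydroxy-2-(4-hydroxyphenyl)-5-methoxychroman-4-one | COc1c(C/C=C(\C)CCC=C(C)C)c(O)cc2c1C(=O)[C@H](O)[C@@H](c1ccc(O)cc1)O2 | target

Total step count: 9. Longest linear sequence: 7 steps (steps 1, 2, 3, 4, 6, 8, 9).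

Steps most likely to fail

Step 8 (key step). The carbenium centre at C4 may collapse by methyl loss to an open-chain ester before ring closure, facial or exo/endo discrimination may be poor, or closure may occur partly at C8. The fallback sets out from 11 and comes back at 16, building the two bonds one after the other with known chemistry. (S)-3-{[(tert-Butyldimethylsilyl)oxy]acetyl}-4-isopropyl-1,3-thiazolidine-2-thione F1, made from the commercial thiazolidinethione and (tert-butyldimethylsilyloxy)acetic acid by carbodiimide coupling, is converted with TiCl4 and i-Pr2NEt (CH2Cl2, −78 °C) into its chelated Z chlorotitanium enolate F2. F2 is combined with 11 and SnCl4; the oxocarbenium ion from 11 should add anti to the isopropyl group through an open transition state, the known course of titanium glycolate enolate additions to acetals, to give the anti adduct (2R,3R)-configured N-acyl thiazolidinethione F3. Brief treatment with LiOH and H2O2 (THF/H2O, 0 °C) removes the auxiliary to give (2R,3R)-2-(tert-butyldimethylsilyloxy)-3-aryloxy-3-arylpropanoic acid F4. TFAA with 2,6-di-tert-butylpyridine (CH2Cl2, 0 °C) converts F4 into its mixed trifluoroacetic anhydride F5, which closes onto C4a by intramolecular Friedel–Crafts acylation to give 16.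

Step 6. The ambident phenoxide may be alkylated at carbon, the α-chloroalkyl ester may transfer its acyl group, and the acylal may be lost by hydrolysis on purification. The fallback sets out from 7 and 8 and comes back at 16, replacing the carboxylate leaving group by a robust benzotriazole N,O-acetal. Aldehyde 8, benzotriazole and SOCl2 give 1-{chloro[4-(tert-butyldimethylsilyloxy)phenyl]methyl}-1H-benzotriazole F6. F6 alkylates sodium phenoxide 10 (THF, 0 °C) to the chromatographically stable 1-{[4-(tert-butyldimethylsilyloxy)phenyl][4-geranyl-3-methoxy-5-(triisopropylsilyloxy)phenoxy]methyl}-1H-benzotriazole F7. F7 is ionised under the conditions of step 8, benzotriazole being expelled on N-protonation, and passes through 14 and 15 to 16.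

Step 4. The rate difference between the two identical silyl ethers may be too small, leading to double or wrong-site desilylation. The fallback sets out from 6 and comes back at 7, replacing rate discrimination by orthogonal silyl groups. Excess TBAF removes both silyl groups to give 4-[(2E)-3,7-dimethylocta-2,6-dien-1-yl]-5-methoxybenzene-1,3-diol F8. The unhindered hydroxyl para to the geranyl chain is silylated selectively (TBSCl 1.0 equiv, imidazole, CH2Cl2, −20 °C) to give 5-(tert-butyldimethylsilyloxy)-2-geranyl-3-methoxyphenol F9. The hindered hydroxyl is capped with TIPSOTf and 2,6-lutidine to give the mixed bis-silyl ether F10. KHF2 in MeOH at rt then cleaves the aryl TBS ether in the presence of the aryl TIPS ether and gives 7.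

Further compounds
F1 | step 8 | (S)-3-{[(tert-butyldimethylsilyl)oxy]acetyl}-4-isopropyl-1,3-thiazolidine-2-thione | CC(C)[C@H]1CSC(=S)N1C(=O)CO[Si](C)(C)C(C)(C)C
F2 | step 8 | Z chlorotitanium enolate of F1 | Cl[Ti](Cl)(Cl)O/C(=C\O[Si](C)(C)C(C)(C)C)N1C(=S)SC[C@@H]1C(C)C
F3 | step 8 | (S)-3-{(2R,3R)-2-(tert-butyldimethylsilyloxy)-3-[4-(tert-butyldimethylsilyloxy)phenyl]-3-[4-geranyl-3-methoxy-5-(triisopropylsilyloxy)phenoxy]propanoyl}-4-isopropyl-1,3-thiazolidine-2-thione | CC(C)[C@H]1CSC(=S)N1C(=O)[C@H](O[Si](C)(C)C(C)(C)C)[C@@H](c1ccc(O[Si](C)(C)C(C)(C)C)cc1)Oc1cc(O[Si](C(C)C)(C(C)C)C(C)C)c(C/C=C(\C)CCC=C(C)C)c(OC)c1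
F4 | step 8 | (2R,3R)-2-(tert-butyldimethylsilyloxy)-3-[4-(tert-butyldimethylsilyloxy)phenyl]-3-[4-geranyl-3-methoxy-5-(triisopropylsilyloxy)phenoxy]propanoic acid | OC(=O)[C@H](O[Si](C)(C)C(C)(C)C)[C@@H](c1ccc(O[Si](C)(C)C(C)(C)C)cc1)Oc1cc(O[Si](C(C)C)(C(C)C)C(C)C)c(C/C=C(\C)CCC=C(C)C)c(OC)c1
F5 | step 8 | mixed trifluoroacetic anhydride of F4 | FC(F)(F)C(=O)OC(=O)[C@H](O[Si](C)(C)C(C)(C)C)[C@@H](c1ccc(O[Si](C)(C)C(C)(C)C)cc1)Oc1cc(O[Si](C(C)C)(C(C)C)C(C)C)c(C/C=C(\C)CCC=C(C)C)c(OC)c1
F6 | step 6 | 1-{chloro[4-(tert-butyldimethylsilyloxy)phenyl]methyl}-1H-benzotriazole (racemic) | ClC(c1ccc(O[Si](C)(C)C(C)(C)C)cc1)n1nnc2ccccc12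
F7 | step 6 | 1-{[4-(tert-butyldimethylsilyloxy)phenyl][4-geranyl-3-methoxy-5-(triisopropylsilyloxy)phenoxy]methyl}-1H-benzotriazole (racemic) | CC(C)(C)[Si](C)(C)Oc1ccc(cc1)C(Oc1cc(O[Si](C(C)C)(C(C)C)C(C)C)c(C/C=C(\C)CCC=C(C)C)c(OC)c1)n1nnc2ccccc12
F8 | step 4 | 4-[(2E)-3,7-dimethylocta-2,6-dien-1-yl]-5-methoxybenzene-1,3-diol | COc1cc(O)cc(O)c1C/C=C(\C)CCC=C(C)C
F9 | step 4 | 5-(tert-butyldimethylsilyloxy)-2-[(2E)-3,7-dimethylocta-2,6-dien-1-yl]-3-methoxyphenol | COc1cc(O[Si](C)(C)C(C)(C)C)cc(O)c1C/C=C(\C)CCC=C(C)C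
F10 | step 4 | 5-(tert-butyldimethylsilyloxy)-2-[(2E)-3,7-dimethylocta-2,6-dien-1-yl]-1-methoxy-3-(triisopropylsilyloxy)benzene | COc1cc(O[Si](C)(C)C(C)(C)C)cc(O[Si](C(C)C)(C(C)C)C(C)C)c1C/C=C(\C)CCC=C(C)C
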